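**Strategy.** The saturated ring of the tetralin (C1–C4, fused to the trioxygenated arene at C8a/C4a) is read as a cyclobutanone into whose C1–C4 bond an aryne has been inserted. Enantiopure trans-2,3-bis(benzyloxymethyl)cyclobutanone already holds C2, C3 and the C1–C4 bond. Its enolate carbon (C4) attacks a 3-methoxyaryne at the future C4a, remote from the C8 methoxy group; the aryl anion at C8a closes onto the carbonyl (C1); strain-driven cleavage of C1–C4 gives the 1-tetralone. Both aryl–carbon bonds and the six-membered ring thus arise in one operation. The pendant aryl group is then added to the C1 ketone and the carbinol reduced to the trans product.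

Key step: step 7

Remark: tetralin numbering is used throughout (C1 carries the pendant aryl group, C4 is the CH2, C8 is the methoxy-bearing peri carbon; target = 1S,2R,3R). In step 2 the (+)-menthyl ester is assumed to give the (1R,2S) ring configuration, the mirror image of the behaviour of the (−)-menthyl ester.

**Step 1**
Reactants: 1 (+)-menthol; 2 fumaryl chloride
Product: 3 di-(+)-menthyl fumarate
Conditions: 1 (2.1 equiv in all), Et3N (2.5 equiv), DMAP (cat.), CH2Cl2, 0 °C → rt
Reagents that add atoms: (+)-menthol (second equivalent of 1), O[C@H]1C[C@@H](C)CC[C@@H]1C(C)C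
Why: DMAP-catalysed esterification in which two equivalents of the secondary alcohol acylate both acid chloride groups of the diacid chloride; no stereocentre is touched and the E geometry is retained.

**Step 2**
Reactants: 3 di-(+)-menthyl fumarate; 4 1,1-dimethoxyethene
Product: 5 di-(+)-menthyl (1R,2S)-3,3-dimethoxycyclobutane-1,2-dicarboxylate
Conditions: iBu2AlCl (2.2 equiv), toluene/hexane, −78 °C; aq. HCl work-up; crystallisation
Reagents that add atoms: none
Why: Lewis-acid-promoted stepwise (2+2) cycloaddition (Michael addition of the ketene acetal to the aluminium-bound fumarate, then ring closure) in which both menthyl groups shield the same face of the acceptor, so the trans diester of (1R,2S) ring configuration should predominate and be upgraded by crystallisation; this sets the future C3 and C2.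

**Step 3**
Reactants: 5 cyclobutane diester
Product: 6 [(1R,2R)-3,3-dimethoxycyclobutane-1,2-diyl]dimethanol
Conditions: LiAlH4, THF, 0 °C → rt; Fieser work-up
Reagents that add atoms: none
Why: LiAlH4 ester reduction gives the two primary alcohols, leaves the ketal and both ring stereocentres untouched and releases the auxiliary for recovery.

**Step 4**
Reactants: 6 diol
Product: 7 (2R,3R)-2,3-bis[(benzyloxy)methyl]-1,1-dimethoxycyclobutane
Conditions: NaH, BnBr, Bu4NI (cat.), THF/DMF, 0 °C → rt
Reagents that add atoms: benzyl bromide, BrCc1ccccc1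
Why: Williamson etherification of both primary alkoxides; benzyl ethers tolerate the amide base, organometallic and acidic steps that follow and fall in the last step.

**Step 5**
Reactants: 7 bis-benzyl ether ketal
Product: 8 (2R,3R)-2,3-bis[(benzyloxy)methyl]cyclobutan-1-one
Conditions: 0.5 M aq. H2SO4, MeCN, rt
Reagents that add atoms: water, O
Why: Acid-catalysed ketal hydrolysis unveils the cyclobutanone; the trans arrangement at the α-carbon is the thermodynamically preferred one, so enolisation should not erode it.

**Step 6**
Reactants: 9 4-bromo-2,6-dimethoxyphenol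
Product: 10 2-(benzyloxy)-5-bromo-1,3-dimethoxybenzene
Conditions: BnBr, K2CO3, DMF, 60 °C
Reagents that add atoms: benzyl bromide, BrCc1ccccc1
Why: Williamson etherification masks the phenol for aryne generation and halogen–lithium exchange; the bromine marks the future C4a.

**Step 7**
Reactants: 8 cyclobutanone; 10 aryl bromide
Product: 15 (2R,3R)-7-(benzyloxy)-2,3-bis[(benzyloxy)methyl]-6,8-dimethoxy-3,4-dihydronaphthalen-1(2H)-one, via lithium enolate 11 (not isolated), via aryne 12 (not isolated), via benzocyclobutenoxide 13 (not isolated), via benzylic organolithium 14 (not isolated)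
Conditions: 8, lithium 2,2,6,6-tetramethylpiperidide (1.1 equiv), THF, −78 °C; then 10 (1.3 equiv) and lithium 2,2,6,6-tetramethylpiperidide (1.5 equiv, slow addition), −78 → −30 °C; AcOH, −78 °C
Reagents that add atoms: none
Why: Proposed new method: kinetic deprotonation of 8 at the unsubstituted C4 methylene gives enolate 11, whose carbon adds to aryne 12 at the carbon remote from the flanking methoxy group (future C4a); the aryl anion so formed ortho to that methoxy group (future C8a) closes 4-exo-trig onto the cyclobutanone carbonyl to give 13, and cleavage of the shared C1–C4 bond of this bicyclo[2.2.0]hexane unit opens both four-membered rings to the conjugated benzylic anion 14, protonated on quench to 15. The closest known reaction types are the two-carbon ring expansion of cycloalkanone enolates by arynes through benzocyclobutenoxides and the acyl-alkylation of arynes with β-keto esters; neither is assumed to be established for a cyclobutanone. The six-membered ring arises by this ring expansion, not by direct cyclisation; the only ring-closing event is the 4-exo-trig addition. No stereocentre of the product is created: C2 and C3 come from 8, the transient centres at C1 and C4 vanish on fragmentation and protonation, and should proton transfer turn 14 into the C2 enolate, protonation on quench should return the more stable diequatorial trans isomer. The step needs regioselective enolisation (hindered amide base, unsubstituted α-carbon) and regioselective aryne addition (inductive bias of the C8 methoxy group next to the aryne), and it needs ring closure to outrun protonation of the aryl anion, which the high electrophilicity of the strained carbonyl should favour.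

**Step 8**
Reactants: 10 aryl bromide; 15 tetralone
Product: 18 (2R,3R)-7-(benzyloxy)-1-[4-(benzyloxy)-3,5-dimethoxyphenyl]-2,3-bis[(benzyloxy)methyl]-6,8-dimethoxy-1,2,3,4-tetrahydronaphthalen-1-ol (C1 epimers), via aryllithium 16 (not isolated), via arylcerium dichloride 17 (not isolated)
Conditions: 10 (1.5 equiv), n-BuLi, THF, −78 °C; anhydrous CeCl3, −78 °C; then 15, −78 → −40 °C; aq. NH4Cl
Reagents that add atoms: none
Why: Halogen–lithium exchange and transmetalation give a weakly basic, strongly nucleophilic organocerium reagent that should undergo 1,2-addition to the hindered, enolisable ketone without β-elimination of benzyl alkoxide; the configuration of the new carbinol centre is irrelevant because it is ionised in step 9.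

**Step 9**
Reactants: 18 tertiary alcohol
Product: 20 (1S,2R,3R)-7-(benzyloxy)-1-[4-(benzyloxy)-3,5-dimethoxyphenyl]-2,3-bis[(benzyloxy)methyl]-6,8-dimethoxy-1,2,3,4-tetrahydronaphthalene, via benzylic cation 19 (not isolated)
Conditions: Et3SiH (5 equiv), TFA (10 equiv), CH2Cl2, −40 → 0 °C
Reagents that add atoms: none
Why: Ionic hydrogenation (Kursanov–Parnes reduction): acid ionises the doubly benzylic alcohol to cation 19, and Et3SiH should deliver hydride axially to the half-chair with both side chains pseudo-equatorial, anti to the pseudo-axial C2–H, so that hydrogen enters cis and the aryl group ends trans to the C2 side chain (1S), the all-trans arrangement of the target.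

**Step 10**
Reactants: 20 tetrabenzyl ether
Product: 21 (6R,7R,8S)-8-(4-hydroxy-3,5-dimethoxyphenyl)-6,7-bis(hydroxymethyl)-1,3-dimethoxy-5,6,7,8-tetrahydronaphthalen-2-ol (target)
Conditions: H2 (1 atm), 10% Pd/C, EtOAc/MeOH, rt
Reagents that add atoms: none
Why: Hydrogenolysis of the four benzyl ethers frees both phenols and both primary alcohols without touching the methyl ethers or the stereocentres.

**Compound list**

1 | (+)-menthol, (1S,2R,5S)-2-isopropyl-5-methylcyclohexan-1-ol | O[C@H]1C[C@@H](C)CC[C@@H]1C(C)C | starting material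
2 | fumaryl chloride | O=C(Cl)/C=C/C(Cl)=O | starting material
3 | di-(+)-menthyl fumarate | O=C(/C=C/C(=O)O[C@H]1C[C@@H](C)CC[C@@H]1C(C)C)O[C@H]1C[C@@H](C)CC[C@@H]1C(C)C | intermediate
4 | 1,1-dimethoxyethene (ketene dimethyl acetal) | C=C(OC)OC | starting material
5 | di-(+)-menthyl (1R,2S)-3,3-dimethoxycyclobutane-1,2-dicarboxylate | COC1(OC)C[C@@H](C(=O)O[C@H]2C[C@@H](C)CC[C@@H]2C(C)C)[C@@H]1C(=O)O[C@H]1C[C@@H](C)CC[C@@H]1C(C)C | intermediate
6 | [(1R,2R)-3,3-dimethoxycyclobutane-1,2-diyl]dimethanol | COC1(OC)C[C@@H](CO)[C@@H]1CO | intermediate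
7 | (2R,3R)-2,3-bis[(benzyloxy)methyl]-1,1-dimethoxycyclobutane | COC1(OC)C[C@@H](COCc2ccccc2)[C@@H]1COCc1ccccc1 | intermediate
8 | (2R,3R)-2,3-bis[(benzyloxy)methyl]cyclobutan-1-one | O=C1C[C@@H](COCc2ccccc2)[C@@H]1COCc1ccccc1 | intermediate
9 | 4-bromo-2,6-dimethoxyphenol | COc1cc(Br)cc(OC)c1O | starting material
10 | 2-(benzyloxy)-5-bromo-1,3-dimethoxybenzene | COc1cc(Br)cc(OC)c1OCc1ccccc1 | intermediate
11 | lithium enolate of 8 (double bond toward the ring CH2) | [Li]OC1=C[C@@H](COCc2ccccc2)[C@@H]1COCc1ccccc1 | intermediate
12 | 4-(benzyloxy)-3,5-dimethoxybenzyne | COC1=C(OCc2ccccc2)C(OC)=CC#C1 | intermediate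
13 | lithium alkoxide of the cis-fused benzocyclobutenol–cyclobutane tricycle (ring-fusion centres transient, side-chain centres as in 8) | [Li]OC12[C@@H](COCc3ccccc3)[C@H](COCc3ccccc3)C1c1cc(OC)c(OCc3ccccc3)c(OC)c21 | intermediate
14 | C4-lithiated form of tetralone 15 (conjugated benzylic anion) | [Li]C1c2cc(OC)c(OCc3ccccc3)c(OC)c2C(=O)[C@@H](COCc2ccccc2)[C@@H]1COCc1ccccc1 | intermediate
15 | (2R,3R)-7-(benzyloxy)-2,3-bis[(benzyloxy)methyl]-6,8-dimethoxy-3,4-dihydronaphthalen-1(2H)-one | O=C1c2c(OC)c(OCc3ccccc3)c(OC)cc2C[C@@H](COCc2ccccc2)[C@@H]1COCc1ccccc1 | intermediate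
16 | [4-(benzyloxy)-3,5-dimethoxyphenyl]lithium | [Li]c1cc(OC)c(OCc2ccccc2)c(OC)c1 | intermediate
17 | [4-(benzyloxy)-3,5-dimethoxyphenyl]cerium dichloride | Cl[Ce](Cl)c1cc(OC)c(OCc2ccccc2)c(OC)c1 | intermediate
18 | (2R,3R)-7-(benzyloxy)-1-[4-(benzyloxy)-3,5-dimethoxyphenyl]-2,3-bis[(benzyloxy)methyl]-6,8-dimethoxy-1,2,3,4-tetrahydronaphthalen-1-ol (C1 epimers) | OC1(c2cc(OC)c(OCc3ccccc3)c(OC)c2)c2c(OC)c(OCc3ccccc3)c(OC)cc2C[C@@H](COCc2ccccc2)[C@@H]1COCc1ccccc1 | intermediate
19 | C1 benzylic cation of 18 as its trifluoroacetate | COc1cc(cc(OC)c1OCc1ccccc1)[C+]1c2c(OC)c(OCc3ccccc3)c(OC)cc2C[C@@H](COCc2ccccc2)[C@@H]1COCc1ccccc1.[O-]C(=O)C(F)(F)F | intermediate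
20 | (1S,2R,3R)-7-(benzyloxy)-1-[4-(benzyloxy)-3,5-dimethoxyphenyl]-2,3-bis[(benzyloxy)methyl]-6,8-dimethoxy-1,2,3,4-tetrahydronaphthalene | COc1cc([C@H]2c3c(OC)c(OCc4ccccc4)c(OC)cc3C[C@@H](COCc3ccccc3)[C@@H]2COCc2ccccc2)cc(OC)c1OCc1ccccc1 | intermediate
21 | (6R,7R,8S)-8-(4-hydroxy-3,5-dimethoxyphenyl)-6,7-bis(hydroxymethyl)-1,3-dimethoxy-5,6,7,8-tetrahydronaphthalen-2-ol | COc1cc([C@H]2c3c(cc(OC)c(O)c3OC)C[C@@H](CO)[C@@H]2CO)cc(OC)c1O | target

**Step count.** Total steps: 10. Longest linear sequence: 9 (steps 1–5 and 7–10; step 6 is a one-step side branch whose product is used in steps 7 and 8).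

**Steps most likely to fail**

1. Step 7 (proposed new method). The aryl anion may be protonated before it closes onto the carbonyl, stopping at α-arylation. The enolate may react at oxygen, or the amide base may add to the aryne. Enolisation toward C2 could be followed by β-elimination of benzyl alkoxide, and anion 14 could be arylated a second time. The fallback is a Haworth-type sequence of known reactions that sets out from 8 (and uses 10) and comes back at 15, making the two aryl–carbon bonds in separate steps. Kinetic silylation of 8 (LiN(iPr)2, Me3SiCl, THF, −78 °C) would give the trimethylsilyl enol ether F1. Ozonolysis (O3, CH2Cl2/MeOH, −78 °C; Me2S) cleaves the former C1=C4 bond to the aldehyde acid F2. The aryl Grignard reagent made from 10 (Mg, THF; 2.2 equiv, the first equivalent forming the carboxylate) adds to the aldehyde, and acidic work-up gives the γ-aryl-γ-butyrolactone F3. Ionic hydrogenolysis of its benzylic C–O bond (Et3SiH, TFA, CH2Cl2) gives the 4-arylbutanoic acid F4. Intramolecular Friedel–Crafts acylation (TFAA, CH2Cl2, 0 °C) at the position ortho to a methoxy group then gives 15.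

2. Step 9. Hydride delivery to the C1 cation may show poor or opposite facial selectivity. C2 may lose its configuration through elimination to the 3,4-dihydronaphthalene and reprotonation, or a benzyloxy oxygen may capture the cation with loss of its benzyl group. The fallback sets out from 15 and comes back at 21; it delivers the aryl group, not the hydride, as the nucleophile to a C1 cation, which inverts the outcome if the face preference is opposite to the one assumed. Reduction of 15 (NaBH4, MeOH/THF, 0 °C) would give the tetralol F5. Friedel–Crafts arylation with 2,6-dimethoxyphenol at its para position (BF3·OEt2, CH2Cl2, −40 °C) gives the 1-aryl tetralin F6 with the pendant phenol free. Hydrogenolysis of F6 (H2, Pd/C) gives 21.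

3. Step 8. The aryl nucleophile may enolise the hindered ketone, with β-elimination of benzyl alkoxide, or fail to add next to the peri methoxy group. The fallback sets out from 15 (and uses 10) and comes back at 20; it forms the C1–aryl bond by carbene cross-coupling in place of carbonyl addition. Condensation of 15 with 4-methylbenzenesulfonohydrazide (MeOH, 60 °C) would give the tosylhydrazone F7. Barluenga coupling with 10 (Pd2(dba)3, XPhos, LiOtBu, dioxane, 100 °C) gives the 1-aryl-3,4-dihydronaphthalene F8 by migratory insertion of the palladium carbene and β-hydride elimination. F8 is the conjugate base of cation 19; under the conditions of step 9 it is protonated at C2 and reduced to 20. C2 is re-formed in this protonation; because protonation is reversible, the cation with both side chains pseudo-equatorial should be the one reduced.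

**Further compounds**

F1 | step 7 | trimethylsilyl enol ether of 8 (double bond toward the ring CH2) | C[Si](C)(C)OC1=C[C@@H](COCc2ccccc2)[C@@H]1COCc1ccccc1
F2 | step 7 | (2R,3R)-2,3-bis[(benzyloxy)methyl]-4-oxobutanoic acid | O=C[C@@H](COCc1ccccc1)[C@H](COCc1ccccc1)C(=O)O
F3 | step 7 | (3R,4R)-3,4-bis[(benzyloxy)methyl]-5-[4-(benzyloxy)-3,5-dimethoxyphenyl]oxolan-2-one (C5 epimers) | O=C1OC(c2cc(OC)c(OCc3ccccc3)c(OC)c2)[C@@H](COCc2ccccc2)[C@@H]1COCc1ccccc1
F4 | step 7 | (2R,3R)-4-[4-(benzyloxy)-3,5-dimethoxyphenyl]-2,3-bis[(benzyloxy)methyl]butanoic acid | COc1cc(C[C@@H](COCc2ccccc2)[C@H](COCc2ccccc2)C(=O)O)cc(OC)c1OCc1ccccc1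
F5 | step 9 | (2R,3R)-7-(benzyloxy)-2,3-bis[(benzyloxy)methyl]-6,8-dimethoxy-1,2,3,4-tetrahydronaphthalen-1-ol (C1 epimers) | OC1c2c(OC)c(OCc3ccccc3)c(OC)cc2C[C@@H](COCc2ccccc2)[C@@H]1COCc1ccccc1
F6 | step 9 | 4-[(1S,2R,3R)-7-(benzyloxy)-2,3-bis[(benzyloxy)methyl]-6,8-dimethoxy-1,2,3,4-tetrahydronaphthalen-1-yl]-2,6-dimethoxyphenol | COc1cc([C@H]2c3c(OC)c(OCc4ccccc4)c(OC)cc3C[C@@H](COCc3ccccc3)[C@@H]2COCc2ccccc2)cc(OC)c1O
F7 | step 8 | 4-methylbenzenesulfonohydrazone of 15 (side-chain configuration unchanged) | Cc1ccc(cc1)S(=O)(=O)NN=C1c2c(OC)c(OCc3ccccc3)c(OC)cc2C[C@@H](COCc2ccccc2)[C@@H]1COCc1ccccc1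
F8 | step 8 | (3R)-7-(benzyloxy)-1-[4-(benzyloxy)-3,5-dimethoxyphenyl]-2,3-bis[(benzyloxy)methyl]-6,8-dimethoxy-3,4-dihydronaphthalene | COc1cc(cc(OC)c1OCc1ccccc1)C1=C(COCc2ccccc2)[C@H](COCc2ccccc2)Cc2cc(OC)c(OCc3ccccc3)c(OC)c12
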